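Siphonaxanthin is numbered below as a carotenoid: C1–C20 on the keto half, primed locants on the half whose ring carries the allylic alcohol (ε ring, C1'–C6').

**Plan**
- Cuts: C11=C12 (Wittig), C8–C9 (Nozaki–Hiyama–Kishi, then oxidation), C11'=C12' (Wittig on the C10 dialdehyde), C9'–C10' (vinyl addition to a C13 enone), C6'–C7' (Heck) and, inside the ε ring, the bond C1'–C6'.
- Enabling feature: in the ε ring the gem-dimethyl carbon C1' is bonded to C6' and the ring alkene is C4'=C5'. The ring is therefore what a tertiary C1' cation gives on 6-endo addition to a C5'=C6' alkene with loss of H-4'. O-3' lies on the tether, 1,4 to C6', where an equatorial group in a chair can relay its configuration.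
- Forward, ε half: (R)-epichlorohydrin → acyclic (8R)-8-acetoxy trienone (steps 1–5) → cation–olefin cyclisation closing the ε ring, the only ring of the skeleton made in the route (step 6) → C15 and C25 phosphonium salts (steps 7–11).
- Forward, β half: the β ring is bought as actinol and extended by C7–C8 (steps 12–15); the C19/C9/C10/C11 unit comes from a propargyl ether (steps 16–19); union, double oxidation, final Wittig and desilylation (steps 20–23).
- Stereochemistry: C3' from epichlorohydrin; C6' by 1,4-induction in step 6; C3 from actinol; 9E from syn-stannylcupration; the other alkenes from syn-carboalumination, Heck coupling and thermodynamically controlled Wittig couplings.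

Key step: step 6

Assumption: (4R,6R)-actinol 21 and the C10 dialdehyde 16, both industrial carotenoid intermediates, are treated as purchasable.

**Route**

Step 1
Reactants: 1 (R)-epichlorohydrin; 2 isopropenylmagnesium bromide
Product: 4 (2R)-2-(2-methylprop-2-en-1-yl)oxirane, via chlorohydrin 3 (not isolated)
Conditions: 2 (1.1 equiv), CuI (10 mol%), THF, −40 °C; aqueous work-up; crude 3, powdered NaOH, Et2O, rt
Reagents that add atoms: none
Why: Copper-catalysed Grignard opening of the epoxide at its CH2 terminus (SN2) and base-induced Williamson closure of the chlorohydrin carry the (R) centre of 1 unchanged into the new epoxide, whose CH carbon is the future C3'.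

Step 2
Reactants: 4 (2R)-2-(2-methylprop-2-en-1-yl)oxirane; 5 lithium acetylide–ethylenediamine complex
Product: 6 (4R)-6-methylhept-6-en-1-yn-4-ol
Conditions: 5 (1.5 equiv), DMSO, 0 °C → rt
Reagents that add atoms: none
Why: SN2 opening of the terminal epoxide by acetylide at the unsubstituted carbon gives the homopropargylic alcohol without touching the stereocentre.

Step 3
Reactants: 6 (4R)-6-methylhept-6-en-1-yn-4-ol
Product: 8 (1E,4R)-1-iodo-2,6-dimethylhepta-1,6-dien-4-ol, via alkenylalane 7 (not isolated)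
Conditions: Me3Al (3 equiv), Cp2ZrCl2 (0.25 equiv), CH2Cl2, 0 °C → rt; then I2, THF, −30 °C
Reagents that add atoms: trimethylaluminium, C[Al](C)C; iodine, II
Why: Zirconium-catalysed syn-carboalumination of the terminal alkyne (Negishi carboalumination, the alcohol carried as its aluminium alkoxide) and iodinolysis with retention should give the (E)-trisubstituted alkenyl iodide, the 1,1-disubstituted alkene being inert to the reagent.

Step 4
Reactants: 8 (1E,4R)-1-iodo-2,6-dimethylhepta-1,6-dien-4-ol; 9 methyl vinyl ketone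
Product: 10 (3E,5E,8R)-8-hydroxy-6,10-dimethylundeca-3,5,10-trien-2-one
Conditions: Pd(OAc)2 (5 mol%), Bu4NCl, NaHCO3, DMF, rt → 40 °C
Reagents that add atoms: none
Why: Heck reaction of the alkenyl iodide with the enone under ligand-free phase-transfer conditions keeps the iodide geometry and gives the (E)-enone; the C–Pd bond is trans to the tether, so insertion into the isopropenyl group cannot compete.

Step 5
Reactants: 10 (3E,5E,8R)-8-hydroxy-6,10-dimethylundeca-3,5,10-trien-2-one
Product: 11 (4R,6E,8E)-2,6-dimethyl-10-oxoundeca-1,6,8-trien-4-yl acetate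
Conditions: Ac2O, pyridine, DMAP (cat.), CH2Cl2, 0 °C → rt
Reagents that add atoms: acetic anhydride, CC(=O)OC(C)=O
Why: DMAP-catalysed acylation; an ester is chosen because a free β-hydroxyl would fragment (retro-Prins) once the tertiary cation of step 6 is formed.

Step 6
Reactants: 11 (4R,6E,8E)-2,6-dimethyl-10-oxoundeca-1,6,8-trien-4-yl acetate
Product: 12 (1R,4R)-3,5,5-trimethyl-4-[(1E)-3-oxobut-1-en-1-yl]cyclohex-2-en-1-yl acetate [(3R,6R)-3-acetoxy-α-ionone]
Conditions: ClSO3H (3 equiv), 2-nitropropane, −78 → −50 °C, 30 min; Et3N, then aq NaHCO3 at −78 °C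
Reagents that add atoms: none
Why: Markovnikov protonation of the isopropenyl group gives the tertiary cation at the future C1', the (E)-trisubstituted alkene adds to it through its CH carbon (future C6') to give the tertiary ring cation at C5', and loss of H-4' leaves the unconjugated C4'=C5' alkene. This is the laboratory version of the ε-cyclase event and the same reaction type as the acid-mediated cation–olefin cyclisation of pseudoionone to α-ionone and of polyprenyl acetates in chlorosulfonic acid at low temperature. The ring closes in the 6-endo-trig mode through a chair transition state. The new stereocentre C6' is controlled by the acetoxy-bearing C3' on the tether: the acetoxy group stays equatorial, because an axial one would be syn-axial to a C1' methyl, and the (E) alkene places the enone arm equatorial, so the 3,6-trans (3R,6R) ring is expected. The step needs initiation at the isopropenyl alkene only, which is the one isolated electron-rich alkene of 11, and proton loss toward C4', which is the kinetic course in α-ionone formation and is protected here because the C3' acetoxy group disfavours the reprotonation at C4' that converts α into conjugated β isomers. It also needs the C3'–O bond to survive, which the ester secures by blocking retro-Prins fragmentation of the β-oxygenated cation and, in its protonated form at low temperature, by resisting ionisation once it has become allylic.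

Step 7
Reactants: 12 (3R,6R)-3-acetoxy-α-ionone; 13 vinylmagnesium bromide
Product: 14 (1R,4R)-4-[(1E)-3-hydroxy-3-methylpenta-1,4-dien-1-yl]-3,5,5-trimethylcyclohex-2-en-1-ol (both epimers at the new carbinol carbon)
Conditions: 13 (4 equiv), THF, −30 → 0 °C
Reagents that add atoms: none
Why: 1,2-Addition of the vinyl Grignard reagent to the enone (the vinyl-ionol reaction), excess reagent also cleaving the acetate; the new tertiary carbinol forms as a mixture that is erased in step 8.

Step 8
Reactants: 14 (1R,4R)-4-[(1E)-3-hydroxy-3-methylpenta-1,4-dien-1-yl]-3,5,5-trimethylcyclohex-2-en-1-ol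
Product: 15 [(2E,4E)-5-[(1R,4R)-4-hydroxy-2,6,6-trimethylcyclohex-2-en-1-yl]-3-methylpenta-2,4-dien-1-yl]triphenylphosphonium bromide
Conditions: PPh3·HBr (1.05 equiv), MeOH, 0 °C → rt
Reagents that add atoms: triphenylphosphine hydrobromide, [Br-].c1ccc(cc1)[PH+](c1ccccc1)c1ccccc1
Why: SN1 ionisation of the doubly allylic tertiary alcohol to a pentadienyl cation and capture by PPh3 at the primary terminus (allylic transposition, the standard C15 Wittig salt formation) should give the thermodynamically preferred (E)-trisubstituted alkene, while the isolated secondary allylic ring alcohol should ionise much more slowly.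

Step 9
Reactants: 15 C15 phosphonium bromide; 16 (2E,4E,6E)-2,7-dimethylocta-2,4,6-trienedial
Product: 18 (2E,4E,6E,8E,10E,12E)-13-[(1R,4R)-4-hydroxy-2,6,6-trimethylcyclohex-2-en-1-yl]-2,7,11-trimethyltrideca-2,4,6,8,10,12-hexaenal, via ylide 17 (not isolated)
Conditions: NaOMe (1.1 equiv), CH2Cl2–MeOH, 0 °C; 16 (2 equiv), rt; then EtOAc, reflux
Reagents that add atoms: none
Why: Wittig olefination of one aldehyde of the excess symmetric dialdehyde by the semi-stabilised ylide is the classic C15 + C10 carotenoid coupling, and the hindered Z isomer of the new disubstituted alkene should isomerise to E on heating.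

Step 10
Reactants: 18 C25 aldehyde
Product: 19 (2E,4E,6E,8E,10E,12E)-13-[(1R,4R)-4-hydroxy-2,6,6-trimethylcyclohex-2-en-1-yl]-2,7,11-trimethyltrideca-2,4,6,8,10,12-hexaen-1-ol
Conditions: NaBH4, MeOH–THF, 0 °C
Reagents that add atoms: none
Why: Borohydride 1,2-reduction of the polyenal to the allylic alcohol.

Step 11
Reactants: 19 C25 alcohol
Product: 20 {(2E,4E,6E,8E,10E,12E)-13-[(1R,4R)-4-hydroxy-2,6,6-trimethylcyclohex-2-en-1-yl]-2,7,11-trimethyltrideca-2,4,6,8,10,12-hexaen-1-yl}triphenylphosphonium bromide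
Conditions: PPh3·HBr (1.05 equiv), MeOH–CH2Cl2, rt
Reagents that add atoms: triphenylphosphine hydrobromide, [Br-].c1ccc(cc1)[PH+](c1ccccc1)c1ccccc1
Why: Acid-mediated SN1 substitution of the polyenylic primary alcohol by PPh3 (Wittig salt formation), which should be far faster than ionisation of the ring alcohol.

Step 12
Reactants: 21 (4R,6R)-4-hydroxy-2,2,6-trimethylcyclohexan-1-one (actinol)
Product: 22 (4R,6R)-4-[(tert-butyldimethylsilyl)oxy]-2,2,6-trimethylcyclohexan-1-one
Conditions: TBSCl, imidazole, DMF, rt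
Reagents that add atoms: tert-butyldimethylsilyl chloride, CC(C)(C)[Si](C)(C)Cl
Why: Imidazole-promoted silylation protects O3 through the enolate and organometallic steps.

Step 13
Reactants: 22 (4R,6R)-4-[(tert-butyldimethylsilyl)oxy]-2,2,6-trimethylcyclohexan-1-one
Product: 24 (4R)-4-[(tert-butyldimethylsilyl)oxy]-2,6,6-trimethylcyclohex-1-en-1-yl trifluoromethanesulfonate, via lithium enolate 23 (not isolated)
Conditions: LDA, THF, −78 → 0 °C; PhNTf2, 0 °C → rt
Reagents that add atoms: N-phenylbis(trifluoromethanesulfonimide), O=S(=O)(N(c1ccccc1)S(=O)(=O)C(F)(F)F)C(F)(F)F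
Why: The ketone has a single enolisable position, so deprotonation and O-sulfonylation of the enolate (enol triflate formation) can give only the tetrasubstituted C5=C6 triflate.

Step 14
Reactants: 24 enol triflate; 25 2-[(E)-2-ethoxyethenyl]-4,4,5,5-tetramethyl-1,3,2-dioxaborolane
Product: 26 tert-butyl({(1R)-4-[(E)-2-ethoxyethenyl]-3,5,5-trimethylcyclohex-3-en-1-yl}oxy)dimethylsilane
Conditions: Pd(PPh3)4 (5 mol%), K3PO4, dioxane–H2O, 85 °C
Reagents that add atoms: none
Why: Suzuki–Miyaura coupling of the hindered cyclohexenyl triflate with the alkenylboronate (oxidative addition to zerovalent palladium, transmetalation, reductive elimination) installs C7 and C8 with retention of the enol ether geometry.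

Step 15
Reactants: 26 dienyl ethyl ether
Product: 27 2-[(4R)-4-[(tert-butyldimethylsilyl)oxy]-2,6,6-trimethylcyclohex-1-en-1-yl]acetaldehyde
Conditions: 0.5 M HCl, THF–H2O, 0 °C
Reagents that add atoms: water, O
Why: Acid-catalysed enol ether hydrolysis by protonation at C7 and loss of ethanol from the hemiacetal gives the β,γ-unsaturated aldehyde; the tetrasubstituted ring alkene stays because protonation at the fully substituted C5 is hindered.

Step 16
Reactants: 28 tert-butyldimethyl(prop-2-yn-1-yloxy)silane; 29 methyl chloroformate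
Product: 31 methyl 4-[(tert-butyldimethylsilyl)oxy]but-2-ynoate, via lithium acetylide 30 (not isolated)
Conditions: n-BuLi, THF, −78 °C; 29, −78 → 0 °C
Reagents that add atoms: none
Why: Deprotonation of the terminal alkyne and C-acylation of the lithium acetylide with the chloroformate.

Step 17
Reactants: 31 methyl 4-[(tert-butyldimethylsilyl)oxy]but-2-ynoate
Product: 32 methyl (2E)-4-[(tert-butyldimethylsilyl)oxy]-3-(tributylstannyl)but-2-enoate
Conditions: Bu3SnH, LDA, THF, −40 °C; CuBr·SMe2, −78 °C; then 31, MeOH (2 equiv), −78 °C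
Reagents that add atoms: tributyltin hydride, CCCC[SnH](CCCC)CCCC
Why: syn-Stannylcupration of the ynoate (conjugate delivery of tin to the β-carbon, kinetic protonation of the alkenylcopper at −78 °C) should give the (E)-β-stannyl enoate in which CH2OTBS (C19) is cis to the ester carbon (C11), the geometry needed at C9=C10.

Step 18
Reactants: 32 stannyl enoate
Product: 33 (2E)-4-[(tert-butyldimethylsilyl)oxy]-3-(tributylstannyl)but-2-en-1-ol
Conditions: iBu2AlH (2.2 equiv), CH2Cl2, −78 °C
Reagents that add atoms: none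
Why: iBu2AlH 1,2-reduction of the enoate to the allylic alcohol leaves the alkenylstannane intact.

Step 19
Reactants: 33 stannyl alcohol
Product: 34 (2E)-4-[(tert-butyldimethylsilyl)oxy]-3-iodobut-2-en-1-ol
Conditions: I2 (1.05 equiv), CH2Cl2, 0 °C
Reagents that add atoms: iodine, II
Why: Iododestannylation (electrophilic ipso substitution) proceeds with retention of alkene geometry.

Step 20
Reactants: 34 iodo alcohol; 27 aldehyde
Product: 35 (2E)-3-{[(tert-butyldimethylsilyl)oxy]methyl}-5-[(4R)-4-[(tert-butyldimethylsilyl)oxy]-2,6,6-trimethylcyclohex-1-en-1-yl]pent-2-ene-1,4-diol (both epimers at C4)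
Conditions: CrCl2 (5 equiv), NiCl2 (2 mol%), DMSO–THF, rt
Reagents that add atoms: none
Why: Nozaki–Hiyama–Kishi coupling (nickel-catalysed formation of the alkenylchromium species and its addition to the aldehyde) tolerates the free hydroxyl and does not enolise the β,γ-unsaturated aldehyde; the new C8 carbinol forms as a mixture that is erased in step 21.

Step 21
Reactants: 35 diol
Product: 36 (2E)-3-{[(tert-butyldimethylsilyl)oxy]methyl}-5-[(4R)-4-[(tert-butyldimethylsilyl)oxy]-2,6,6-trimethylcyclohex-1-en-1-yl]-4-oxopent-2-enal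
Conditions: Dess–Martin periodinane (3 equiv), pyridine, CH2Cl2, 0 °C → rt
Reagents that add atoms: none
Why: Dess–Martin oxidation of both allylic alcohols gives the C8 ketone and the C11 aldehyde in one operation under buffered conditions that should not move the C5=C6 alkene.

Step 22
Reactants: 20 C25 phosphonium bromide; 36 keto aldehyde
Product: 38 (3R,3'R,6'R)-3,19-bis[(tert-butyldimethylsilyl)oxy]-3'-hydroxy-7,8-dihydro-β,ε-caroten-8-one, via ylide 37 (not isolated)
Conditions: 1,2-epoxybutane, EtOH–CH2Cl2, 50 °C, dark; then EtOAc, reflux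
Reagents that add atoms: none
Why: Wittig olefination under base-free conditions (the epoxide is the proton acceptor) lets the semi-stabilised ylide react with the aldehyde in preference to the ketone and forms C11=C12, the hindered 11Z isomer being expected to isomerise to all-E on heating.

Step 23
Reactants: 38 bis-silyl ether
Product: 39 siphonaxanthin, (3R,3'R,6'R)-3,3',19-trihydroxy-7,8-dihydro-β,ε-caroten-8-one
Conditions: TBAF, AcOH (1:1), THF, 0 °C → rt
Reagents that add atoms: none
Why: Fluoride-mediated desilylation buffered with acetic acid removes both silyl ethers without ionising the allylic C3' alcohol or conjugating the β,γ-unsaturated ketone.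

**Compound list**

1 | (R)-epichlorohydrin | ClC[C@H]1CO1 | starting material
2 | isopropenylmagnesium bromide | CC(=C)[Mg]Br | starting material
3 | (2R)-1-chloro-4-methylpent-4-en-2-ol | ClC[C@H](O)CC(C)=C | intermediate (not isolated)
4 | (2R)-2-(2-methylprop-2-en-1-yl)oxirane | C=C(C)C[C@@H]1CO1 | intermediate
5 | lithium acetylide–ethylenediamine complex | [Li+].[C-]#C.NCCN | starting material
6 | (4R)-6-methylhept-6-en-1-yn-4-ol | C#CC[C@H](O)CC(C)=C | intermediate
7 | [(1E,4R)-4-(dimethylalumanyloxy)-2,6-dimethylhepta-1,6-dien-1-yl]dimethylalumane | C[Al](C)/C=C(C)/C[C@H](O[Al](C)C)CC(C)=C | intermediate (not isolated)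
8 | (1E,4R)-1-iodo-2,6-dimethylhepta-1,6-dien-4-ol | I/C=C(C)/C[C@H](O)CC(C)=C | intermediate
9 | methyl vinyl ketone | CC(=O)C=C | starting material
10 | (3E,5E,8R)-8-hydroxy-6,10-dimethylundeca-3,5,10-trien-2-one | CC(=O)/C=C/C=C(C)/C[C@H](O)CC(C)=C | intermediate
11 | (4R,6E,8E)-2,6-dimethyl-10-oxoundeca-1,6,8-trien-4-yl acetate | CC(=O)/C=C/C=C(C)/C[C@H](OC(C)=O)CC(C)=C | intermediate
12 | (1R,4R)-3,5,5-trimethyl-4-[(1E)-3-oxobut-1-en-1-yl]cyclohex-2-en-1-yl acetate | CC1=C[C@H](OC(C)=O)CC(C)(C)[C@H]1/C=C/C(C)=O | intermediate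
13 | vinylmagnesium bromide | C=C[Mg]Br | starting material
14 | (1R,4R)-4-[(1E)-3-hydroxy-3-methylpenta-1,4-dien-1-yl]-3,5,5-trimethylcyclohex-2-en-1-ol, both epimers at the side-chain carbinol | CC1=C[C@H](O)CC(C)(C)[C@H]1/C=C/C(C)(O)C=C | intermediate
15 | [(2E,4E)-5-[(1R,4R)-4-hydroxy-2,6,6-trimethylcyclohex-2-en-1-yl]-3-methylpenta-2,4-dien-1-yl]triphenylphosphonium bromide | CC1=C[C@H](O)CC(C)(C)[C@H]1/C=C/C(C)=C/C[P+](c1ccccc1)(c1ccccc1)c1ccccc1.[Br-] | intermediate
16 | (2E,4E,6E)-2,7-dimethylocta-2,4,6-trienedial | O=C/C(C)=C/C=C/C=C(C)/C=O | starting material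
17 | triphenylphosphonium ylide of 15 | CC1=C[C@H](O)CC(C)(C)[C@H]1/C=C/C(C)=C/C=P(c1ccccc1)(c1ccccc1)c1ccccc1 | intermediate (not isolated)
18 | (2E,4E,6E,8E,10E,12E)-13-[(1R,4R)-4-hydroxy-2,6,6-trimethylcyclohex-2-en-1-yl]-2,7,11-trimethyltrideca-2,4,6,8,10,12-hexaenal | CC1=C[C@H](O)CC(C)(C)[C@H]1/C=C/C(C)=C/C=C/C(C)=C/C=C/C=C(C)/C=O | intermediate
19 | (2E,4E,6E,8E,10E,12E)-13-[(1R,4R)-4-hydroxy-2,6,6-trimethylcyclohex-2-en-1-yl]-2,7,11-trimethyltrideca-2,4,6,8,10,12-hexaen-1-ol | CC1=C[C@H](O)CC(C)(C)[C@H]1/C=C/C(C)=C/C=C/C(C)=C/C=C/C=C(C)/CO | intermediate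
20 | {(2E,4E,6E,8E,10E,12E)-13-[(1R,4R)-4-hydroxy-2,6,6-trimethylcyclohex-2-en-1-yl]-2,7,11-trimethyltrideca-2,4,6,8,10,12-hexaen-1-yl}triphenylphosphonium bromide | CC1=C[C@H](O)CC(C)(C)[C@H]1/C=C/C(C)=C/C=C/C(C)=C/C=C/C=C(C)/C[P+](c1ccccc1)(c1ccccc1)c1ccccc1.[Br-] | intermediate
21 | (4R,6R)-4-hydroxy-2,2,6-trimethylcyclohexan-1-one (actinol) | O=C1[C@H](C)C[C@@H](O)CC1(C)C | starting material
22 | (4R,6R)-4-[(tert-butyldimethylsilyl)oxy]-2,2,6-trimethylcyclohexan-1-one | O=C1[C@H](C)C[C@@H](O[Si](C)(C)C(C)(C)C)CC1(C)C | intermediate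
23 | lithium (4R)-4-[(tert-butyldimethylsilyl)oxy]-2,6,6-trimethylcyclohex-1-en-1-olate | [Li]OC1=C(C)C[C@@H](O[Si](C)(C)C(C)(C)C)CC1(C)C | intermediate (not isolated)
24 | (4R)-4-[(tert-butyldimethylsilyl)oxy]-2,6,6-trimethylcyclohex-1-en-1-yl trifluoromethanesulfonate | FC(F)(F)S(=O)(=O)OC1=C(C)C[C@@H](O[Si](C)(C)C(C)(C)C)CC1(C)C | intermediate
25 | 2-[(E)-2-ethoxyethenyl]-4,4,5,5-tetramethyl-1,3,2-dioxaborolane | CCO/C=C/B1OC(C)(C)C(C)(C)O1 | starting material
26 | tert-butyl({(1R)-4-[(E)-2-ethoxyethenyl]-3,5,5-trimethylcyclohex-3-en-1-yl}oxy)dimethylsilane | CCO/C=C/C1=C(C)C[C@@H](O[Si](C)(C)C(C)(C)C)CC1(C)C | intermediate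
27 | 2-[(4R)-4-[(tert-butyldimethylsilyl)oxy]-2,6,6-trimethylcyclohex-1-en-1-yl]acetaldehyde | O=CCC1=C(C)C[C@@H](O[Si](C)(C)C(C)(C)C)CC1(C)C | intermediate
28 | tert-butyldimethyl(prop-2-yn-1-yloxy)silane | C#CCO[Si](C)(C)C(C)(C)C | starting material
29 | methyl chloroformate | COC(=O)Cl | starting material
30 | {3-[(tert-butyldimethylsilyl)oxy]prop-1-yn-1-yl}lithium | [Li]C#CCO[Si](C)(C)C(C)(C)C | intermediate (not isolated)
31 | methyl 4-[(tert-butyldimethylsilyl)oxy]but-2-ynoate | COC(=O)C#CCO[Si](C)(C)C(C)(C)C | intermediate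
32 | methyl (2E)-4-[(tert-butyldimethylsilyl)oxy]-3-(tributylstannyl)but-2-enoate | COC(=O)/C=C(\CO[Si](C)(C)C(C)(C)C)[Sn](CCCC)(CCCC)CCCC | intermediate
33 | (2E)-4-[(tert-butyldimethylsilyl)oxy]-3-(tributylstannyl)but-2-en-1-ol | OC/C=C(\CO[Si](C)(C)C(C)(C)C)[Sn](CCCC)(CCCC)CCCC | intermediate
34 | (2E)-4-[(tert-butyldimethylsilyl)oxy]-3-iodobut-2-en-1-ol | OC/C=C(\CO[Si](C)(C)C(C)(C)C)I | intermediate
35 | (2E)-3-{[(tert-butyldimethylsilyl)oxy]methyl}-5-[(4R)-4-[(tert-butyldimethylsilyl)oxy]-2,6,6-trimethylcyclohex-1-en-1-yl]pent-2-ene-1,4-diol, both epimers at C4 | OC/C=C(\CO[Si](C)(C)C(C)(C)C)C(O)CC1=C(C)C[C@@H](O[Si](C)(C)C(C)(C)C)CC1(C)C | intermediate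
36 | (2E)-3-{[(tert-butyldimethylsilyl)oxy]methyl}-5-[(4R)-4-[(tert-butyldimethylsilyl)oxy]-2,6,6-trimethylcyclohex-1-en-1-yl]-4-oxopent-2-enal | O=C/C=C(\CO[Si](C)(C)C(C)(C)C)C(=O)CC1=C(C)C[C@@H](O[Si](C)(C)C(C)(C)C)CC1(C)C | intermediate
37 | triphenylphosphonium ylide of 20 | CC1=C[C@H](O)CC(C)(C)[C@H]1/C=C/C(C)=C/C=C/C(C)=C/C=C/C=C(C)/C=P(c1ccccc1)(c1ccccc1)c1ccccc1 | intermediate (not isolated)
38 | (3R,3'R,6'R)-3,19-bis[(tert-butyldimethylsilyl)oxy]-3'-hydroxy-7,8-dihydro-β,ε-caroten-8-one | CC1=C[C@H](O)CC(C)(C)[C@H]1/C=C/C(C)=C/C=C/C(C)=C/C=C/C=C(C)/C=C/C=C(\CO[Si](C)(C)C(C)(C)C)C(=O)CC1=C(C)C[C@@H](O[Si](C)(C)C(C)(C)C)CC1(C)C | intermediate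
39 | siphonaxanthin, (3R,3'R,6'R)-3,3',19-trihydroxy-7,8-dihydro-β,ε-caroten-8-one | CC1=C[C@H](O)CC(C)(C)[C@H]1/C=C/C(C)=C/C=C/C(C)=C/C=C/C=C(C)/C=C/C=C(\CO)C(=O)CC1=C(C)C[C@@H](O)CC1(C)C | target

**Step count and risks**

Total steps: 23. Longest linear sequence: 13 (steps 1–11, 22, 23).

Step 6 is the most likely to fail. The O-protonated dienone may be too poor a nucleophile at the temperature at which the acetate is safe, so that on warming the newly allylic C3'–O bond ionises; the ring cation may also lose a proton toward C6' or its methyl group. The fallback sets out from 6 and comes back at 12; it closes the ring before the enone is attached, on a substrate whose internal alkene is isolated. Alkynol 6 is carboaluminated as in step 3 to alkenylalane 7, which is turned into its ate complex with n-BuLi and trapped with paraformaldehyde to give the diol (2E,5R)-3,7-dimethylocta-2,7-diene-1,5-diol F1. Chloroacetylation of the primary allylic hydroxyl (ClCH2COCl, 2,4,6-collidine, −78 °C) and then acetylation of the secondary one give the mixed diester F2. ClSO3H in 2-nitropropane at −78 °C (the geranyl acetate type of cyclisation) should give the ring diester F3 under the same 1,4-induction. K2CO3 in MeOH at 0 °C should cleave only the chloroacetate and give the primary alcohol F4. Dess–Martin oxidation gives the ring aldehyde F5, and Wittig reaction with 1-(triphenylphosphoranylidene)propan-2-one gives the (E)-enone 12.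

Step 22 is the second risk. The ylide may add in conjugate fashion to the doubly activated ene-dione aldehyde or enolise it at C7, and the C9=C10 bond of 36 may isomerise before olefination. The fallback sets out from 34 (with 20 and 27) and comes back at 39; it joins the polyene first and makes the ketone last. MnO2 oxidation of 34 gives the iodo enal F6. Wittig reaction with 20 under the conditions of step 22 gives the C29 alkenyl iodide F7. TBSCl and imidazole protect the ring hydroxyl to give the bis-silyl iodide F8. Nozaki–Hiyama–Kishi coupling with 27 under the conditions of step 20 gives the C8 carbinol F9. Dess–Martin oxidation gives the tris-silyl ketone F10, and the conditions of step 23 remove all three silyl groups to give 39.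

Step 8 is the third risk. Under HBr the ring allylic alcohol may ionise as well, and the pentadienyl cation may lose H-6' to give a ring-conjugated triene. The fallback sets out from 12 and comes back at 15; it builds the C15 unit without acid. Horner–Wadsworth–Emmons reaction of 12 with diethyl (cyanomethyl)phosphonate and NaH gives the dienyl nitrile F11, with the E isomer expected to dominate. iBu2AlH at −78 °C reduces the nitrile to the aldehyde and removes the acetate, giving the hydroxy dienal F12. NaBH4 gives the dienol F13. PPh3 and CBr4 at −30 °C (Appel conditions, neutral) convert the primary dienylic alcohol into the bromide F14, and further PPh3 gives 15, from which the minor geometric isomer is removed by crystallisation.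

**Further compounds**

F1 | step 6 | (2E,5R)-3,7-dimethylocta-2,7-diene-1,5-diol | OC/C=C(C)/C[C@H](O)CC(C)=C
F2 | step 6 | (2E,5R)-5-acetoxy-3,7-dimethylocta-2,7-dien-1-yl chloroacetate | ClCC(=O)OC/C=C(C)/C[C@H](OC(C)=O)CC(C)=C
F3 | step 6 | [(1R,4R)-4-acetoxy-2,6,6-trimethylcyclohex-2-en-1-yl]methyl chloroacetate | CC1=C[C@H](OC(C)=O)CC(C)(C)[C@H]1COC(=O)CCl
F4 | step 6 | (1R,4R)-4-(hydroxymethyl)-3,5,5-trimethylcyclohex-2-en-1-yl acetate | CC1=C[C@H](OC(C)=O)CC(C)(C)[C@H]1CO
F5 | step 6 | (1R,4R)-4-formyl-3,5,5-trimethylcyclohex-2-en-1-yl acetate | CC1=C[C@H](OC(C)=O)CC(C)(C)[C@H]1C=O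
F6 | step 22 | (2E)-4-[(tert-butyldimethylsilyl)oxy]-3-iodobut-2-enal | O=C/C=C(\CO[Si](C)(C)C(C)(C)C)I
F7 | step 22 | (1R,4R)-4-[(1E,3E,5E,7E,9E,11E,13E,15E)-17-[(tert-butyldimethylsilyl)oxy]-16-iodo-3,7,12-trimethylheptadeca-1,3,5,7,9,11,13,15-octaen-1-yl]-3,5,5-trimethylcyclohex-2-en-1-ol | CC1=C[C@H](O)CC(C)(C)[C@H]1/C=C/C(C)=C/C=C/C(C)=C/C=C/C=C(C)/C=C/C=C(\CO[Si](C)(C)C(C)(C)C)I
F8 | step 22 | tert-butyldimethylsilyl ether of F7 at the ring hydroxyl | CC1=C[C@H](O[Si](C)(C)C(C)(C)C)CC(C)(C)[C@H]1/C=C/C(C)=C/C=C/C(C)=C/C=C/C=C(C)/C=C/C=C(\CO[Si](C)(C)C(C)(C)C)I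
F9 | step 22 | (3R,3'R,6'R)-3,3',19-tris[(tert-butyldimethylsilyl)oxy]-7,8-dihydro-β,ε-caroten-8-ol, both epimers at C8 | CC1=C[C@H](O[Si](C)(C)C(C)(C)C)CC(C)(C)[C@H]1/C=C/C(C)=C/C=C/C(C)=C/C=C/C=C(C)/C=C/C=C(\CO[Si](C)(C)C(C)(C)C)C(O)CC1=C(C)C[C@@H](O[Si](C)(C)C(C)(C)C)CC1(C)C
F10 | step 22 | (3R,3'R,6'R)-3,3',19-tris[(tert-butyldimethylsilyl)oxy]-7,8-dihydro-β,ε-caroten-8-one | CC1=C[C@H](O[Si](C)(C)C(C)(C)C)CC(C)(C)[C@H]1/C=C/C(C)=C/C=C/C(C)=C/C=C/C=C(C)/C=C/C=C(\CO[Si](C)(C)C(C)(C)C)C(=O)CC1=C(C)C[C@@H](O[Si](C)(C)C(C)(C)C)CC1(C)C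
F11 | step 8 | (1R,4R)-4-[(1E,3E)-4-cyano-3-methylbuta-1,3-dien-1-yl]-3,5,5-trimethylcyclohex-2-en-1-yl acetate | CC1=C[C@H](OC(C)=O)CC(C)(C)[C@H]1/C=C/C(C)=C/C#N
F12 | step 8 | (2E,4E)-5-[(1R,4R)-4-hydroxy-2,6,6-trimethylcyclohex-2-en-1-yl]-3-methylpenta-2,4-dienal | CC1=C[C@H](O)CC(C)(C)[C@H]1/C=C/C(C)=C/C=O
F13 | step 8 | (2E,4E)-5-[(1R,4R)-4-hydroxy-2,6,6-trimethylcyclohex-2-en-1-yl]-3-methylpenta-2,4-dien-1-ol | CC1=C[C@H](O)CC(C)(C)[C@H]1/C=C/C(C)=C/CO
F14 | step 8 | (1R,4R)-4-[(1E,3E)-5-bromo-3-methylpenta-1,3-dien-1-yl]-3,5,5-trimethylcyclohex-2-en-1-ol | CC1=C[C@H](O)CC(C)(C)[C@H]1/C=C/C(C)=C/CBr
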